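**Retrosynthetic overview**
1. Target ⇐ C8 ketone (hydride reduction sets C8) ⇐ 8-epi alcohol ⇐ C7–C8 ring closure: light-driven, chromium-catalysed Barbier allylation of a C8 aldehyde by a 3-(bromomethyl)butenolide.
2. Butenolide ⇐ ring-closing metathesis of a C6 2-(bromomethyl)acrylate onto a C6 vinyl group; tiglate (C2) and acetate (C15) are placed before that.
3. Z-C1=C10 ⇐ hydroxyl-directed trans-hydroalumination/iodination of a C2 propargylic alcohol, then Negishi coupling with a C9–C8 acetal unit.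
4. C2 and the C4=C5 alkene ⇐ [2,3]-Wittig rearrangement inside a seven-membered silylene, transferring chirality from C5–O to C2.
5. C5/C6 ⇐ methyl 3,4-O-isopropylidene-L-threonate. Ring order: temporary silylene, then butenolide, then the ten-membered carbocycle last.

Assumption: ester 1 (catalogue compound derived from L-ascorbic acid) is taken as the purchasable chiral starting material. Labels C1–C15 are germacrane numbers of the target (C6 lactone oxygen, C8 hydroxyl, C2 tiglate, C15 acetoxymethyl, C14 methyl on C10, C13 exocyclic methylene).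

**Step 1**
Reactants: 1 methyl (2R)-2-[(4S)-2,2-dimethyl-1,3-dioxolan-4-yl]-2-hydroxyacetate; 2 1-bromobut-2-yne
Product: 3 methyl (2R)-2-(but-2-yn-1-yloxy)-2-[(4S)-2,2-dimethyl-1,3-dioxolan-4-yl]acetate
Conditions: Ag2O, CaSO4, Et2O, rt, dark
Reagents that add atoms: none
Why: Silver-oxide-promoted Williamson O-alkylation of the α-hydroxy ester with the propargylic bromide runs under near-neutral conditions, so the ester-bearing stereocentre (C5) is not epimerised and the acetonide is untouched.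

**Step 2**
Reactants: 3 methyl (2R)-2-(but-2-yn-1-yloxy)-2-[(4S)-2,2-dimethyl-1,3-dioxolan-4-yl]acetate
Product: 5 (4S)-4-{(1S)-1-(but-2-yn-1-yloxy)-2-[(trimethylsilyl)methyl]prop-2-en-1-yl}-2,2-dimethyl-1,3-dioxolane, via bis(silylmethyl) carbinol 4 (not isolated)
Conditions: Me3SiCH2MgCl, CeCl3, THF, −78 °C to rt; then SiO2, CH2Cl2, rt
Reagents that add atoms: (trimethylsilyl)methylmagnesium chloride, C[Si](C)(C)C[Mg]Cl
Why: Double addition of the weakly basic organocerium reagent to the ester and silica-promoted Peterson elimination of one β-silyl group (Bunnelle allylsilane synthesis) give the 2-substituted allylsilane without touching the α-alkoxy stereocentre or the propargylic ether.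

**Step 3**
Reactants: 5 (4S)-4-{(1S)-1-(but-2-yn-1-yloxy)-2-[(trimethylsilyl)methyl]prop-2-en-1-yl}-2,2-dimethyl-1,3-dioxolane
Product: 6 (2S,3S)-3-(but-2-yn-1-yloxy)-4-[(trimethylsilyl)methyl]pent-4-ene-1,2-diol
Conditions: AcOH/H2O (4:1), rt
Reagents that add atoms: none
Why: Mild acidic hydrolysis of the terminal isopropylidene ketal frees the 1,2-diol without protodesilylating the allylsilane, and no bond to a stereocentre is broken.

**Step 4**
Reactants: 6 (2S,3S)-3-(but-2-yn-1-yloxy)-4-[(trimethylsilyl)methyl]pent-4-ene-1,2-diol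
Product: 8 (2S)-2-{(1S)-1-(but-2-yn-1-yloxy)-2-[(trimethylsilyl)methyl]prop-2-en-1-yl}oxirane, via primary tosylate 7 (not isolated)
Conditions: NaH, 1-tosylimidazole, THF, 0 °C to rt
Reagents that add atoms: none
Why: Selective sulfonylation of the primary alkoxide followed by intramolecular Williamson closure by the secondary alkoxide gives the terminal epoxide with retention at C6, because only the primary C–O bond is exchanged.

**Step 5**
Reactants: 8 (2S)-2-{(1S)-1-(but-2-yn-1-yloxy)-2-[(trimethylsilyl)methyl]prop-2-en-1-yl}oxirane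
Product: 9 (3S,4S)-4-(but-2-yn-1-yloxy)-5-[(trimethylsilyl)methyl]hexa-1,5-dien-3-ol
Conditions: Me3SI, nBuLi, THF, −10 °C to rt
Reagents that add atoms: trimethylsulfonium iodide, C[S+](C)C.[I-]
Why: Dimethylsulfonium methylide opens the epoxide at its CH2 terminus and base-induced loss of dimethyl sulfide from the β-alkoxy sulfonium salt (one-carbon epoxide-to-allylic-alcohol homologation) gives the vinyl carbinol with C6 unchanged.

**Step 6**
Reactants: 9 (3S,4S)-4-(but-2-yn-1-yloxy)-5-[(trimethylsilyl)methyl]hexa-1,5-dien-3-ol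
Product: 11 (3S,4S)-3-(but-2-yn-1-yloxy)-2-methylidenehex-5-ene-1,4-diol, via epoxysilane 10 (not isolated)
Conditions: mCPBA, NaHCO3, CH2Cl2, 0 °C; then TsOH·H2O (cat.), THF/H2O, rt
Reagents that add atoms: 3-chloroperbenzoic acid, OOC(=O)c1cccc(Cl)c1
Why: The electron-rich 1,1-disubstituted allylsilane alkene is epoxidised much faster than the vinyl group or the alkyne, and acid-induced β-elimination of silicon from the epoxysilane (Peterson-type opening) gives the 2-substituted allylic alcohol that carries the future C15 oxygen.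

**Step 7**
Reactants: 11 (3S,4S)-3-(but-2-yn-1-yloxy)-2-methylidenehex-5-ene-1,4-diol
Product: 12 (4S,5S)-5-(but-2-yn-1-yloxy)-2,2-di-tert-butyl-4-ethenyl-6-methylidene-1,3,2-dioxasilepane
Conditions: tBu2Si(OTf)2, 2,6-lutidine, CH2Cl2, 0 °C to rt
Reagents that add atoms: di-tert-butylsilyl bis(trifluoromethanesulfonate), CC(C)(C)[Si](OS(=O)(=O)C(F)(F)F)(OS(=O)(=O)C(F)(F)F)C(C)(C)C
Why: Silylene formation ties the C15 and C6 hydroxyls into a seven-membered ring, which protects both against the strong bases to come and holds C6 and C15 on the same side, so the alkene made in step 8 can only have the required geometry.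

**Step 8**
Reactants: 12 (4S,5S)-5-(but-2-yn-1-yloxy)-2,2-di-tert-butyl-4-ethenyl-6-methylidene-1,3,2-dioxasilepane
Product: 13 (2S)-1-[(4S)-2,2-di-tert-butyl-4-ethenyl-4,7-dihydro-1,3,2-dioxasilepin-6-yl]pent-3-yn-2-ol
Conditions: nBuLi, THF, −78 °C; then H2O
Reagents that add atoms: none
Why: Deprotonation of the propargylic OCH2 and suprafacial [2,3]-Wittig rearrangement onto the exocyclic methylene form the C2–C3 bond and the ring-locked C4=C5 alkene (C6 cis to C15); the C5–O stereocentre is consumed and its chirality passes to C2 through the envelope transition state with the propynyl group exo (away from the silylene ring), predicted to give the 2S carbinol.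

**Step 9**
Reactants: 13 (2S)-1-[(4S)-2,2-di-tert-butyl-4-ethenyl-4,7-dihydro-1,3,2-dioxasilepin-6-yl]pent-3-yn-2-ol
Product: 15 (2S,3Z)-1-[(4S)-2,2-di-tert-butyl-4-ethenyl-4,7-dihydro-1,3,2-dioxasilepin-6-yl]-4-iodopent-3-en-2-ol, via cyclic alkenylalanate 14 (not isolated)
Conditions: NaAlH2(OCH2CH2OMe)2 (Red-Al), THF, 0 °C; then I2, −78 to 0 °C
Reagents that add atoms: iodine, II
Why: Hydroxyl-directed trans-hydroalumination places aluminium on the distal alkyne carbon in a five-membered alkoxyalanate and iodinolysis with retention gives the vinyl iodide with iodine cis to the carbinol and methyl trans, which fixes the C1=C10 geometry.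

**Step 10**
Reactants: 15 (2S,3Z)-1-[(4S)-2,2-di-tert-butyl-4-ethenyl-4,7-dihydro-1,3,2-dioxasilepin-6-yl]-4-iodopent-3-en-2-ol; 16 (1,3-dioxolan-2-ylmethyl)zinc bromide
Product: 17 (2S,3Z)-1-[(4S)-2,2-di-tert-butyl-4-ethenyl-4,7-dihydro-1,3,2-dioxasilepin-6-yl]-5-(1,3-dioxolan-2-yl)-4-methylpent-3-en-2-ol
Conditions: Pd(PPh3)4 (5 mol %), THF, 50 °C
Reagents that add atoms: none
Why: Negishi cross-coupling under zerovalent palladium catalysis replaces iodine with retention of alkene geometry, installing C9 and the masked C8 aldehyde cis to C2.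

**Step 11**
Reactants: 17 (2S,3Z)-1-[(4S)-2,2-di-tert-butyl-4-ethenyl-4,7-dihydro-1,3,2-dioxasilepin-6-yl]-5-(1,3-dioxolan-2-yl)-4-methylpent-3-en-2-ol; 18 (2E)-2-methylbut-2-enoyl chloride
Product: 19 (2S,3Z)-1-[(4S)-2,2-di-tert-butyl-4-ethenyl-4,7-dihydro-1,3,2-dioxasilepin-6-yl]-5-(1,3-dioxolan-2-yl)-4-methylpent-3-en-2-yl (2E)-2-methylbut-2-enoate
Conditions: pyridine, DMAP (cat.), CH2Cl2, 0 °C to rt
Reagents that add atoms: none
Why: DMAP-catalysed acylation of the only free hydroxyl forms the tiglate at the acyl carbon, so C2 keeps its configuration and the tiglate keeps its E geometry.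

**Step 12**
Reactants: 19 (2S,3Z)-1-[(4S)-2,2-di-tert-butyl-4-ethenyl-4,7-dihydro-1,3,2-dioxasilepin-6-yl]-5-(1,3-dioxolan-2-yl)-4-methylpent-3-en-2-yl (2E)-2-methylbut-2-enoate
Product: 20 (2Z,4S,6Z,8S)-1-(1,3-dioxolan-2-yl)-8-hydroxy-6-(hydroxymethyl)-2-methyldeca-2,6,9-trien-4-yl (2E)-2-methylbut-2-enoate
Conditions: HF·pyridine, pyridine, THF, 0 °C to rt
Reagents that add atoms: none
Why: Buffered fluoride cleaves both Si–O bonds of the silylene (desilylation) while the allylic tiglate and the dioxolane survive, releasing the primary C15 and secondary C6 hydroxyls.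

**Step 13**
Reactants: 20 (2Z,4S,6Z,8S)-1-(1,3-dioxolan-2-yl)-8-hydroxy-6-(hydroxymethyl)-2-methyldeca-2,6,9-trien-4-yl (2E)-2-methylbut-2-enoate
Product: 21 (2Z,4S,6Z,8S)-6-(acetoxymethyl)-1-(1,3-dioxolan-2-yl)-8-hydroxy-2-methyldeca-2,6,9-trien-4-yl (2E)-2-methylbut-2-enoate
Conditions: Ac2O, 2,4,6-collidine, CH2Cl2, −20 °C
Reagents that add atoms: acetic anhydride, CC(=O)OC(C)=O
Why: Kinetically selective esterification acetylates the primary allylic hydroxyl far faster than the hindered bis-allylic secondary one at low temperature with a weak base.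

**Step 14**
Reactants: 21 (2Z,4S,6Z,8S)-6-(acetoxymethyl)-1-(1,3-dioxolan-2-yl)-8-hydroxy-2-methyldeca-2,6,9-trien-4-yl (2E)-2-methylbut-2-enoate; 22 2-(bromomethyl)prop-2-enoic acid
Product: 23 (2Z,4S,6Z,8S)-6-(acetoxymethyl)-8-{[2-(bromomethyl)prop-2-enoyl]oxy}-1-(1,3-dioxolan-2-yl)-2-methyldeca-2,6,9-trien-4-yl (2E)-2-methylbut-2-enoate
Conditions: DCC, DMAP (cat.), CH2Cl2, 0 °C
Reagents that add atoms: none
Why: Steglich esterification acylates the remaining C6 hydroxyl without breaking the C6–O bond, giving the diene needed for butenolide closure with C6 unchanged.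

**Step 15**
Reactants: 23 (2Z,4S,6Z,8S)-6-(acetoxymethyl)-8-{[2-(bromomethyl)prop-2-enoyl]oxy}-1-(1,3-dioxolan-2-yl)-2-methyldeca-2,6,9-trien-4-yl (2E)-2-methylbut-2-enoate
Product: 24 (2Z,4S,6Z)-6-(acetoxymethyl)-7-[(2R)-4-(bromomethyl)-5-oxo-2,5-dihydrofuran-2-yl]-1-(1,3-dioxolan-2-yl)-2-methylhepta-2,6-dien-4-yl (2E)-2-methylbut-2-enoate
Conditions: second-generation Grubbs catalyst RuCl2(=CHPh)(H2IMes)(PCy3) (5 mol %), toluene (0.01 M), 80 °C
Reagents that add atoms: none
Why: Ring-closing metathesis between the terminal C6 vinyl group and the acrylate alkene (the trisubstituted alkenes and the tiglate are inert) expels ethene and forms the 3-(bromomethyl)butenolide with C6 as its γ-carbon.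

**Step 16**
Reactants: 24 (2Z,4S,6Z)-6-(acetoxymethyl)-7-[(2R)-4-(bromomethyl)-5-oxo-2,5-dihydrofuran-2-yl]-1-(1,3-dioxolan-2-yl)-2-methylhepta-2,6-dien-4-yl (2E)-2-methylbut-2-enoate
Product: 25 (3Z,5S,7Z)-7-(acetoxymethyl)-8-[(2R)-4-(bromomethyl)-5-oxo-2,5-dihydrofuran-2-yl]-3-methyl-1-oxoocta-3,7-dien-5-yl (2E)-2-methylbut-2-enoate
Conditions: LiBF4, MeCN/H2O (49:1), 50 °C
Reagents that add atoms: water, O
Why: Mild Lewis-acid-assisted acetal hydrolysis unmasks the β,γ-unsaturated aldehyde under conditions too weak to ionise the allylic esters or move the C1=C10 alkene into conjugation; the aldehyde is used immediately.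

**Step 17**
Reactants: 25 (3Z,5S,7Z)-7-(acetoxymethyl)-8-[(2R)-4-(bromomethyl)-5-oxo-2,5-dihydrofuran-2-yl]-3-methyl-1-oxoocta-3,7-dien-5-yl (2E)-2-methylbut-2-enoate
Product: 26 (3aR,4S,6Z,8S,10Z,11aR)-10-(acetoxymethyl)-4-hydroxy-6-methyl-3-methylidene-2-oxo-2,3,3a,4,5,8,9,11a-octahydrocyclodeca[b]furan-8-yl (2E)-2-methylbut-2-enoate
Conditions: CrCl2 (20 mol %), 4CzIPN (2 mol %), Hantzsch ester (1.5 equiv), DMF (0.002 M), 450 nm LEDs, rt
Reagents that add atoms: none
Why: Proposed new method: under blue light the photocatalyst 4CzIPN, reductively quenched by the Hantzsch ester, turns over a catalytic CrCl2/CrCl3 couple that converts the allylic bromide into a nucleophilic allylchromium species, which adds through its γ-carbon C7 to the tethered aldehyde in a closed six-membered transition state and so closes the ten-membered ring while shifting the double bond to the exocyclic position; attack on the butenolide face opposite the C5 substituent sets C7 as R (trans lactone) and the chair with C9 equatorial gives the 8S carbinol, which is corrected in steps 18 and 19; the closest known reactions are the stoichiometric CrCl2 Nozaki–Hiyama–Kishi allylation of aldehydes with 3-(bromomethyl)butenolides, CrCl2-mediated Barbier macrocyclisations to germacranolides and intermolecular photoredox/chromium allylations of aldehydes, none of which is a photocatalytic, chromium-catalytic macrocyclisation.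

**Step 18**
Reactants: 26 (3aR,4S,6Z,8S,10Z,11aR)-10-(acetoxymethyl)-4-hydroxy-6-methyl-3-methylidene-2-oxo-2,3,3a,4,5,8,9,11a-octahydrocyclodeca[b]furan-8-yl (2E)-2-methylbut-2-enoate
Product: 27 (3aS,6Z,8S,10Z,11aR)-10-(acetoxymethyl)-6-methyl-3-methylidene-2,4-dioxo-2,3,3a,4,5,8,9,11a-octahydrocyclodeca[b]furan-8-yl (2E)-2-methylbut-2-enoate
Conditions: Dess–Martin periodinane, NaHCO3, CH2Cl2, 0 °C
Reagents that add atoms: none
Why: Buffered Dess–Martin oxidation converts the C8 carbinol to the ketone under neutral conditions, erasing the C8 configuration from step 17 without moving either β,γ-alkene into conjugation or touching C7; the ketone is reduced at once without storage.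

**Step 19**
Reactants: 27 (3aS,6Z,8S,10Z,11aR)-10-(acetoxymethyl)-6-methyl-3-methylidene-2,4-dioxo-2,3,3a,4,5,8,9,11a-octahydrocyclodeca[b]furan-8-yl (2E)-2-methylbut-2-enoate
Product: 28 (3aR,4R,6Z,8S,10Z,11aR)-10-(acetoxymethyl)-4-hydroxy-6-methyl-3-methylidene-2-oxo-2,3,3a,4,5,8,9,11a-octahydrocyclodeca[b]furan-8-yl (2E)-2-methylbut-2-enoate
Conditions: NaBH4, CeCl3·7H2O, MeOH, −78 °C
Reagents that add atoms: none
Why: Luche 1,2-reduction is selective for the ketone over the α-methylene lactone and the enoate, and in the ring conformer with C9 anti to C11 the hydride enters C8 from the open face next to H7 (Felkin–Anh, anti to the C6 branch and away from the lactone), giving the 8R alcohol.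

**Compound list**
1 | methyl (2R)-2-[(4S)-2,2-dimethyl-1,3-dioxolan-4-yl]-2-hydroxyacetate (methyl 3,4-O-isopropylidene-L-threonate) | COC(=O)[C@H](O)[C@@H]1COC(C)(C)O1 | starting material
2 | 1-bromobut-2-yne | CC#CCBr | starting material
3 | methyl (2R)-2-(but-2-yn-1-yloxy)-2-[(4S)-2,2-dimethyl-1,3-dioxolan-4-yl]acetate | COC(=O)[C@H](OCC#CC)[C@@H]1COC(C)(C)O1 | intermediate
4 | 2-{(R)-(but-2-yn-1-yloxy)[(4S)-2,2-dimethyl-1,3-dioxolan-4-yl]methyl}-1,3-bis(trimethylsilyl)propan-2-ol | C[Si](C)(C)CC(O)(C[Si](C)(C)C)[C@H](OCC#CC)[C@@H]1COC(C)(C)O1 | intermediate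
5 | (4S)-4-{(1S)-1-(but-2-yn-1-yloxy)-2-[(trimethylsilyl)methyl]prop-2-en-1-yl}-2,2-dimethyl-1,3-dioxolane | C=C(C[Si](C)(C)C)[C@H](OCC#CC)[C@@H]1COC(C)(C)O1 | intermediate
6 | (2S,3S)-3-(but-2-yn-1-yloxy)-4-[(trimethylsilyl)methyl]pent-4-ene-1,2-diol | C=C(C[Si](C)(C)C)[C@H](OCC#CC)[C@@H](O)CO | intermediate
7 | (2S,3S)-3-(but-2-yn-1-yloxy)-2-hydroxy-4-[(trimethylsilyl)methyl]pent-4-en-1-yl 4-methylbenzenesulfonate | C=C(C[Si](C)(C)C)[C@H](OCC#CC)[C@@H](O)COS(=O)(=O)c1ccc(C)cc1 | intermediate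
8 | (2S)-2-{(1S)-1-(but-2-yn-1-yloxy)-2-[(trimethylsilyl)methyl]prop-2-en-1-yl}oxirane | C=C(C[Si](C)(C)C)[C@H](OCC#CC)[C@@H]1CO1 | intermediate
9 | (3S,4S)-4-(but-2-yn-1-yloxy)-5-[(trimethylsilyl)methyl]hexa-1,5-dien-3-ol | C=C(C[Si](C)(C)C)[C@H](OCC#CC)[C@@H](O)C=C | intermediate
10 | (3S,4R)-4-(but-2-yn-1-yloxy)-4-{2-[(trimethylsilyl)methyl]oxiran-2-yl}but-1-en-3-ol (both configurations at the oxirane carbon) | C[Si](C)(C)CC1(CO1)[C@H](OCC#CC)[C@@H](O)C=C | intermediate
11 | (3S,4S)-3-(but-2-yn-1-yloxy)-2-methylidenehex-5-ene-1,4-diol | C=C(CO)[C@H](OCC#CC)[C@@H](O)C=C | intermediate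
12 | (4S,5S)-5-(but-2-yn-1-yloxy)-2,2-di-tert-butyl-4-ethenyl-6-methylidene-1,3,2-dioxasilepane | C=C1CO[Si](C(C)(C)C)(C(C)(C)C)O[C@@H](C=C)[C@H]1OCC#CC | intermediate
13 | (2S)-1-[(4S)-2,2-di-tert-butyl-4-ethenyl-4,7-dihydro-1,3,2-dioxasilepin-6-yl]pent-3-yn-2-ol | CC#C[C@@H](O)CC1=C[C@H](C=C)O[Si](C(C)(C)C)(C(C)(C)C)OC1 | intermediate
14 | sodium bis(2-methoxyethoxy)aluminate chelate of 13: five-membered oxa-aluminacycle with aluminium on C10 (cis to C2) and on the C2 oxygen | C/C1=C/[C@H](CC2=C[C@H](C=C)O[Si](C(C)(C)C)(C(C)(C)C)OC2)O[Al-]1(OCCOC)OCCOC.[Na+] | intermediate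
15 | (2S,3Z)-1-[(4S)-2,2-di-tert-butyl-4-ethenyl-4,7-dihydro-1,3,2-dioxasilepin-6-yl]-4-iodopent-3-en-2-ol | C/C(I)=C/[C@@H](O)CC1=C[C@H](C=C)O[Si](C(C)(C)C)(C(C)(C)C)OC1 | intermediate
16 | (1,3-dioxolan-2-ylmethyl)zinc bromide | Br[Zn]CC1OCCO1 | starting material
17 | (2S,3Z)-1-[(4S)-2,2-di-tert-butyl-4-ethenyl-4,7-dihydro-1,3,2-dioxasilepin-6-yl]-5-(1,3-dioxolan-2-yl)-4-methylpent-3-en-2-ol | C/C(CC1OCCO1)=C/[C@@H](O)CC1=C[C@H](C=C)O[Si](C(C)(C)C)(C(C)(C)C)OC1 | intermediate
18 | (2E)-2-methylbut-2-enoyl chloride (tigloyl chloride) | C/C=C(\C)C(Cl)=O | starting material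
19 | (2S,3Z)-1-[(4S)-2,2-di-tert-butyl-4-ethenyl-4,7-dihydro-1,3,2-dioxasilepin-6-yl]-5-(1,3-dioxolan-2-yl)-4-methylpent-3-en-2-yl (2E)-2-methylbut-2-enoate | C/C(CC1OCCO1)=C/[C@@H](OC(=O)/C(C)=C/C)CC1=C[C@H](C=C)O[Si](C(C)(C)C)(C(C)(C)C)OC1 | intermediate
20 | (2Z,4S,6Z,8S)-1-(1,3-dioxolan-2-yl)-8-hydroxy-6-(hydroxymethyl)-2-methyldeca-2,6,9-trien-4-yl (2E)-2-methylbut-2-enoate | C/C(CC1OCCO1)=C/[C@@H](OC(=O)/C(C)=C/C)C/C(CO)=C/[C@@H](O)C=C | intermediate
21 | (2Z,4S,6Z,8S)-6-(acetoxymethyl)-1-(1,3-dioxolan-2-yl)-8-hydroxy-2-methyldeca-2,6,9-trien-4-yl (2E)-2-methylbut-2-enoate | C/C(CC1OCCO1)=C/[C@@H](OC(=O)/C(C)=C/C)C/C(COC(C)=O)=C/[C@@H](O)C=C | intermediate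
22 | 2-(bromomethyl)prop-2-enoic acid | C=C(CBr)C(=O)O | starting material
23 | (2Z,4S,6Z,8S)-6-(acetoxymethyl)-8-{[2-(bromomethyl)prop-2-enoyl]oxy}-1-(1,3-dioxolan-2-yl)-2-methyldeca-2,6,9-trien-4-yl (2E)-2-methylbut-2-enoate | C/C(CC1OCCO1)=C/[C@@H](OC(=O)/C(C)=C/C)C/C(COC(C)=O)=C/[C@@H](OC(=O)C(=C)CBr)C=C | intermediate
24 | (2Z,4S,6Z)-6-(acetoxymethyl)-7-[(2R)-4-(bromomethyl)-5-oxo-2,5-dihydrofuran-2-yl]-1-(1,3-dioxolan-2-yl)-2-methylhepta-2,6-dien-4-yl (2E)-2-methylbut-2-enoate | C/C(CC1OCCO1)=C/[C@@H](OC(=O)/C(C)=C/C)C/C(COC(C)=O)=C/[C@H]1OC(=O)C(CBr)=C1 | intermediate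
25 | (3Z,5S,7Z)-7-(acetoxymethyl)-8-[(2R)-4-(bromomethyl)-5-oxo-2,5-dihydrofuran-2-yl]-3-methyl-1-oxoocta-3,7-dien-5-yl (2E)-2-methylbut-2-enoate | C/C(CC=O)=C/[C@@H](OC(=O)/C(C)=C/C)C/C(COC(C)=O)=C/[C@H]1OC(=O)C(CBr)=C1 | intermediate
26 | (3aR,4S,6Z,8S,10Z,11aR)-10-(acetoxymethyl)-4-hydroxy-6-methyl-3-methylidene-2-oxo-2,3,3a,4,5,8,9,11a-octahydrocyclodeca[b]furan-8-yl (2E)-2-methylbut-2-enoate (8-epimer of the target in germacrane numbering) | C=C1C(=O)O[C@@H]2/C=C(\COC(C)=O)C[C@H](OC(=O)/C(C)=C/C)/C=C(/C)C[C@H](O)[C@@H]12 | intermediate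
27 | (3aS,6Z,8S,10Z,11aR)-10-(acetoxymethyl)-6-methyl-3-methylidene-2,4-dioxo-2,3,3a,4,5,8,9,11a-octahydrocyclodeca[b]furan-8-yl (2E)-2-methylbut-2-enoate | C=C1C(=O)O[C@@H]2/C=C(\COC(C)=O)C[C@H](OC(=O)/C(C)=C/C)/C=C(/C)CC(=O)[C@@H]12 | intermediate
28 | (3aR,4R,6Z,8S,10Z,11aR)-10-(acetoxymethyl)-4-hydroxy-6-methyl-3-methylidene-2-oxo-2,3,3a,4,5,8,9,11a-octahydrocyclodeca[b]furan-8-yl (2E)-2-methylbut-2-enoate (CNP0129394.2) | C=C1C(=O)O[C@@H]2/C=C(\COC(C)=O)C[C@H](OC(=O)/C(C)=C/C)/C=C(/C)C[C@@H](O)[C@@H]12 | target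

**Totals and risks**
Total step count: 19. Longest linear sequence: 19 (the route is fully linear from 1).

The three steps most likely to fail are steps 8, 17 and 19.

The [2,3]-Wittig rearrangement of step 8 fixes the alkene geometry through the ring, but the sense of chirality transfer to C2 rests on the exo preference of the propynyl group. The fallback sets out from 12 and comes back to the route at 13. If the rearrangement of 12 gives mainly the C2 epimer (2R)-1-[(4S)-2,2-di-tert-butyl-4-ethenyl-4,7-dihydro-1,3,2-dioxasilepin-6-yl]pent-3-yn-2-ol F1, that propargylic alcohol is inverted by a Mitsunobu reaction with 4-nitrobenzoic acid (PPh3, DIAD, THF, 0 °C). This gives (2S)-1-[(4S)-2,2-di-tert-butyl-4-ethenyl-4,7-dihydro-1,3,2-dioxasilepin-6-yl]pent-3-yn-2-yl 4-nitrobenzoate F2, and methanolysis (K2CO3, MeOH, 0 °C) then returns 13.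

The photochemical ring closure of step 17 is the new reaction and the most uncertain one. Catalytic chromium turnover at 2 mM may be slow, and the β,γ-unsaturated aldehyde or the bromide may be reduced before ring closure. The fallback sets out from 25 and comes back to the route at 26. It gives up photocatalysis altogether and uses the classical stoichiometric Nozaki–Hiyama–Kishi allylation (CrCl2, 10 equiv, THF/DMF, syringe-pump addition, rt, dark), in which the allylchromium reagent arises by two-electron oxidative addition of divalent chromium; this is a known way to close germacranolide rings. No new compound is made on this path (entry F0).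

The reduction of step 19 depends on the conformation of the ten-membered ketone, and ketone 27 from step 18 is itself prone to enolisation towards C7. If the C9-anti-to-C6 conformer reacts, the hydride gives back the 8S alcohol 26. The fallback sets out from 26 and comes back to the route at 28, so it bypasses ketone 27. It inverts C8 by SN2 instead of by oxidation and reduction: a Mitsunobu reaction with formic acid (PPh3, DIAD, THF, 0 °C) gives (3aR,4R,6Z,8S,10Z,11aR)-10-(acetoxymethyl)-4-(formyloxy)-6-methyl-3-methylidene-2-oxo-2,3,3a,4,5,8,9,11a-octahydrocyclodeca[b]furan-8-yl (2E)-2-methylbut-2-enoate F3. Brief treatment with KHCO3 in MeOH at 0 °C then removes only the formate and gives 28.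

**Further compounds**
F1 | step 8 | (2R)-1-[(4S)-2,2-di-tert-butyl-4-ethenyl-4,7-dihydro-1,3,2-dioxasilepin-6-yl]pent-3-yn-2-ol | CC#C[C@H](O)CC1=C[C@H](C=C)O[Si](C(C)(C)C)(C(C)(C)C)OC1
F2 | step 8 | (2S)-1-[(4S)-2,2-di-tert-butyl-4-ethenyl-4,7-dihydro-1,3,2-dioxasilepin-6-yl]pent-3-yn-2-yl 4-nitrobenzoate | CC#C[C@@H](OC(=O)c1ccc(cc1)[N+](=O)[O-])CC1=C[C@H](C=C)O[Si](C(C)(C)C)(C(C)(C)C)OC1
F0 | step 17 | none | none
F3 | step 19 | (3aR,4R,6Z,8S,10Z,11aR)-10-(acetoxymethyl)-4-(formyloxy)-6-methyl-3-methylidene-2-oxo-2,3,3a,4,5,8,9,11a-octahydrocyclodeca[b]furan-8-yl (2E)-2-methylbut-2-enoate | C=C1C(=O)O[C@@H]2/C=C(\COC(C)=O)C[C@H](OC(=O)/C(C)=C/C)/C=C(/C)C[C@@H](OC=O)[C@@H]12
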